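**Plan** (primed locants = lower epiafzelechin unit, unprimed = upper flavan unit)

1. Retrosynthesis: the six O-benzyl groups come off last. The pyran ring of the upper flavan unit is cut across O1–C2 and C3–C4 (retro oxa-[4+2]) to an ortho-quinone methide of upper ring A plus 4-benzyloxystyrene. Its precursor, a 2-hydroxybenzhydrol, is cut at C4–C8' to an 8'-lithiated perbenzyl epiafzelechin and 4-(benzyloxy)-2-hydroxybenzaldehyde.
2. Forward: (−)-epiafzelechin supplies the lower unit with both rings intact; it is benzylated, brominated at C8', lithiated and added to the salicylaldehyde. The upper pyran ring is built last by a catalytic asymmetric dehydrative cycloaddition, and hydrogenolysis gives the target.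
3. Enabling feature: in upper ring A the oxygen O1 sits on C8a, ortho to C4a, so a carbinol at C4 dehydrates to the oxadiene O1=C8a–C4a=C4. The 4-oxygenated aryl on C2 makes the styrene a polarised two-carbon partner that delivers C3 and C2.
4. Stereochemistry: C2' and C3' (R,R) come from (−)-epiafzelechin. C4 (S) comes from the chiral phosphoramide anion bound to the quinone methide. C2 (S) comes from the endo, 2,4-cis mode of the cycloaddition.

Key step: step 5

Assumptions: (−)-epiafzelechin, 4-(benzyloxy)-2-hydroxybenzaldehyde and 4-benzyloxystyrene are taken as purchasable. The catalyst enantiomer is chosen for the (2S,4S) sense of the new ring; which antipode gives this sense cannot be predicted with confidence and is to be fixed on a model benzhydrol.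

**Step 1**
Reactants: 1 (−)-epiafzelechin
Product: 2 (2R,3R)-5,7-bis(benzyloxy)-2-[4-(benzyloxy)phenyl]chroman-3-ol
Conditions: BnBr (3.3 equiv), K2CO3, DMF, 0 °C → rt
Reagents that add atoms: benzyl bromide, BrCc1ccccc1
Why: Williamson ether synthesis in which carbonate deprotonates only the three phenols, so the secondary 3-OH stays free and neither stereocentre is touched.

**Step 2**
Reactants: 2 (2R,3R)-5,7-bis(benzyloxy)-2-[4-(benzyloxy)phenyl]chroman-3-ol
Product: 3 (2R,3R)-3,5,7-tris(benzyloxy)-2-[4-(benzyloxy)phenyl]chroman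
Conditions: NaH, BnBr, n-Bu4NI (cat.), DMF, 0 °C → rt
Reagents that add atoms: benzyl bromide, BrCc1ccccc1
Why: Williamson ether synthesis on the secondary alkoxide; with all phenols already capped no phenoxide can open the pyran ring, so C2 and C3 should keep their configuration.

**Step 3**
Reactants: 3 (2R,3R)-3,5,7-tris(benzyloxy)-2-[4-(benzyloxy)phenyl]chroman
Product: 4 (2R,3R)-3,5,7-tris(benzyloxy)-2-[4-(benzyloxy)phenyl]-8-bromochroman
Conditions: NBS (1.0 equiv), CH2Cl2, −78 °C → 0 °C
Reagents that add atoms: N-bromosuccinimide, O=C1CCC(=O)N1Br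
Why: Electrophilic aromatic bromination of the phloroglucinol-type ring A, which is far more electron-rich than the 4-benzyloxyphenyl ring; in O-benzylated flavan-3-ols one equivalent of NBS at low temperature is known to go to C8 in preference to C6.

**Step 4**
Reactants: 4 (2R,3R)-3,5,7-tris(benzyloxy)-2-[4-(benzyloxy)phenyl]-8-bromochroman; 5 4-(benzyloxy)-2-hydroxybenzaldehyde
Product: 8 [4-(benzyloxy)-2-hydroxyphenyl][(2R,3R)-3,5,7-tris(benzyloxy)-2-[4-(benzyloxy)phenyl]chroman-8-yl]methanol as a mixture of carbinol epimers, via sodium 5-(benzyloxy)-2-formylphenoxide 6 (not isolated), via 8-lithio flavan 7 (not isolated)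
Conditions: 5, NaH, THF, 0 °C; separately 4, n-BuLi, THF, −78 °C; aryllithium added to the phenoxide, −78 → −20 °C; aq NH4Cl; chromatography on Et3N-deactivated silica
Reagents that add atoms: none
Why: Bromine–lithium exchange followed by 1,2-addition of the aryllithium to the aldehyde; the phenol of 5 is converted to its sodium salt beforehand so that it cannot protonate 7, and the new carbinol centre need not be controlled because it becomes trigonal in step 5.

**Step 5**
Reactants: 8 [4-(benzyloxy)-2-hydroxyphenyl][(2R,3R)-3,5,7-tris(benzyloxy)-2-[4-(benzyloxy)phenyl]chroman-8-yl]methanol; 9 4-benzyloxystyrene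
Product: 11 (2R,3R)-3,5,7-tris(benzyloxy)-2-[4-(benzyloxy)phenyl]-8-{(2S,4S)-7-(benzyloxy)-2-[4-(benzyloxy)phenyl]chroman-4-yl}chroman, via ortho-quinone methide 10 (not isolated)
Conditions: 3,3'-bis(2,4,6-triisopropylphenyl)-1,1'-binaphthyl-2,2'-diyl N-(trifluoromethylsulfonyl)phosphoramide (10 mol %) as the antipode that leads to the (2S,4S) ring, 9 (3 equiv), 5 Å MS, toluene, −40 °C, slow addition of 8
Reagents that add atoms: none
Why: The chiral acid protonates the benzylic hydroxyl of 8, water leaves, and quinone methide 10 (oxadiene O1=C8a–C4a=C4 of upper ring A) stays hydrogen-bonded and ion-paired to the chiral anion while the terminal CH2 of 9 attacks C4 and the ring oxygen captures the developing 4-benzyloxybenzylic cation at C2, an asynchronous inverse-electron-demand oxa-[4+2] cycloaddition. The closest known reaction type is the chiral N-triflylphosphoramide-catalysed cycloaddition of ortho-hydroxybenzhydrols with styrenes to cis-2,4-diarylchromans. The upper pyran ring closes in the [4+2] mode, C3–C4 forming ahead of O1–C2, which is the bond that completes the six-membered ring. C4 (S) is set by the catalyst, whose 3,3'-aryl groups shield one face of the bound quinone methide; C2 (S) follows from C4 through the endo transition state on the E-configured methide, giving the 2,4-cis ring, which is also the diequatorial isomer favoured if O1–C2 ionises reversibly. Regioselectivity (aryl on C2, not C3) is secured by the 4-benzyloxy group of 9, which stabilises positive charge on the carbon that bonds to oxygen; face selectivity has to come from the catalyst because the stereocentres of the lower unit lie three bonds from C8' on an aryl ring twisted out of the quinone methide plane and should bias the faces only weakly.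

**Step 6**
Reactants: 11 (2R,3R)-3,5,7-tris(benzyloxy)-2-[4-(benzyloxy)phenyl]-8-{(2S,4S)-7-(benzyloxy)-2-[4-(benzyloxy)phenyl]chroman-4-yl}chroman
Product: 12 (2R,3R)-8-[(2S,4S)-7-hydroxy-2-(4-hydroxyphenyl)chroman-4-yl]-2-(4-hydroxyphenyl)chroman-3,5,7-triol
Conditions: H2 (1 atm), Pd(OH)2/C, THF–MeOH, rt
Reagents that add atoms: none
Why: Hydrogenolysis of the six benzyl ethers under neutral conditions at atmospheric pressure, under which the cyclic benzylic C2–O1 bonds of flavans and the C4 methine should be retained, so no stereocentre is affected.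

**Compound list**

1 | (−)-epiafzelechin, (2R,3R)-2-(4-hydroxyphenyl)chroman-3,5,7-triol | c1c(O)cc(O)c2c1O[C@H](c1ccc(O)cc1)[C@H](O)C2 | starting material
2 | (2R,3R)-5,7-bis(benzyloxy)-2-[4-(benzyloxy)phenyl]chroman-3-ol | c1c(OCc5ccccc5)cc(OCc5ccccc5)c2c1O[C@H](c1ccc(OCc5ccccc5)cc1)[C@H](O)C2 | intermediate
3 | (2R,3R)-3,5,7-tris(benzyloxy)-2-[4-(benzyloxy)phenyl]chroman | c1c(OCc5ccccc5)cc(OCc5ccccc5)c2c1O[C@H](c1ccc(OCc5ccccc5)cc1)[C@H](OCc5ccccc5)C2 | intermediate
4 | (2R,3R)-3,5,7-tris(benzyloxy)-2-[4-(benzyloxy)phenyl]-8-bromochroman | Brc1c(OCc5ccccc5)cc(OCc5ccccc5)c2c1O[C@H](c1ccc(OCc5ccccc5)cc1)[C@H](OCc5ccccc5)C2 | intermediate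
5 | 4-(benzyloxy)-2-hydroxybenzaldehyde | O=Cc1ccc(OCc2ccccc2)cc1O | starting material
6 | sodium 5-(benzyloxy)-2-formylphenoxide | [Na+].[O-]c1cc(OCc2ccccc2)ccc1C=O | intermediate
7 | [(2R,3R)-3,5,7-tris(benzyloxy)-2-[4-(benzyloxy)phenyl]chroman-8-yl]lithium | [Li]c1c(OCc5ccccc5)cc(OCc5ccccc5)c2c1O[C@H](c1ccc(OCc5ccccc5)cc1)[C@H](OCc5ccccc5)C2 | intermediate
8 | [4-(benzyloxy)-2-hydroxyphenyl][(2R,3R)-3,5,7-tris(benzyloxy)-2-[4-(benzyloxy)phenyl]chroman-8-yl]methanol (carbinol epimers) | OC(c1ccc(OCc5ccccc5)cc1O)c1c(OCc5ccccc5)cc(OCc5ccccc5)c2c1O[C@H](c1ccc(OCc5ccccc5)cc1)[C@H](OCc5ccccc5)C2 | intermediate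
9 | 4-benzyloxystyrene, 1-(benzyloxy)-4-vinylbenzene | C=Cc1ccc(OCc2ccccc2)cc1 | starting material
10 | (6E)-3-(benzyloxy)-6-{[(2R,3R)-3,5,7-tris(benzyloxy)-2-[4-(benzyloxy)phenyl]chroman-8-yl]methylidene}cyclohexa-2,4-dien-1-one | O=C1C=C(OCc5ccccc5)C=C/C1=C\c1c(OCc5ccccc5)cc(OCc5ccccc5)c2c1O[C@H](c1ccc(OCc5ccccc5)cc1)[C@H](OCc5ccccc5)C2 | intermediate
11 | (2R,3R)-3,5,7-tris(benzyloxy)-2-[4-(benzyloxy)phenyl]-8-{(2S,4S)-7-(benzyloxy)-2-[4-(benzyloxy)phenyl]chroman-4-yl}chroman | c5ccccc5COc1ccc([C@@H]2C[C@H](c3c(OCc5ccccc5)cc(OCc5ccccc5)c4c3O[C@H](c3ccc(OCc5ccccc5)cc3)[C@H](OCc5ccccc5)C4)c3ccc(OCc5ccccc5)cc3O2)cc1 | intermediate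
12 | (2R,3R)-8-[(2S,4S)-7-hydroxy-2-(4-hydroxyphenyl)chroman-4-yl]-2-(4-hydroxyphenyl)chroman-3,5,7-triol | Oc1ccc([C@@H]2C[C@H](c3c(O)cc(O)c4c3O[C@H](c3ccc(O)cc3)[C@H](O)C4)c3ccc(O)cc3O2)cc1 | target

Total step count: 6. Longest linear sequence: 6 steps (1 → 12).

**Steps most likely to fail**

Step 5. What may go wrong: loss of facial control, because the large twisted lower unit may fit the catalyst pocket poorly or its own preference may oppose that of the catalyst; acid-induced oligomerisation of the styrene; self-condensation of the quinone methide. Fallback (auxiliary control under basic conditions, no acid), setting out from bromide 4 and aldehyde 5 and returning at 11: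
- Aldehyde 5 is treated with Boc2O (DMAP cat., i-Pr2NEt, THF) to give 4-(benzyloxy)-2-[(tert-butoxycarbonyl)oxy]benzaldehyde F1.
- (1R,2S)-2-Phenylcyclohexanol is vinylated with ethyl vinyl ether and catalytic Hg(OAc)2 to give (1R,2S)-2-phenylcyclohexyl vinyl ether F2; the antipodal alcohol is taken if a model shows the opposite facial sense.
- Aryllithium 7, made from 4 as in step 4, is transmetalated with MgBr2·OEt2 to [(2R,3R)-3,5,7-tris(benzyloxy)-2-[4-(benzyloxy)phenyl]chroman-8-yl]magnesium bromide F3.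
- F3 is added to F1 in the presence of excess F2 at −78 °C and the mixture is warmed. Addition, migration of the Boc group to the new alkoxide and magnesium-assisted loss of tert-butyl carbonate generate quinone methide 10. The enol ether traps it endo on the face left open by the phenyl group of the auxiliary, which should give the 2,4-cis acetal (2R,3R)-3,5,7-tris(benzyloxy)-2-[4-(benzyloxy)phenyl]-8-{(2S,4S)-7-(benzyloxy)-2-[(1R,2S)-2-phenylcyclohexyloxy]chroman-4-yl}chroman F4. Three components are joined in one operation and C4 is fixed by the auxiliary.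
- Mild aqueous acid (CSA, THF–H2O) hydrolyses F4 to the lactol (4S)-7-(benzyloxy)-4-[(2R,3R)-3,5,7-tris(benzyloxy)-2-[4-(benzyloxy)phenyl]chroman-8-yl]chroman-2-ol F5 and returns the auxiliary alcohol.
- Excess 4-(benzyloxy)phenylmagnesium bromide (THF, 0 °C) opens F5 to (3S)-3-[4-(benzyloxy)-2-hydroxyphenyl]-1-[4-(benzyloxy)phenyl]-3-[(2R,3R)-3,5,7-tris(benzyloxy)-2-[4-(benzyloxy)phenyl]chroman-8-yl]propan-1-ol F6 as carbinol epimers.
- Catalytic PPTS in CH2Cl2 ionises the 4-benzyloxybenzylic alcohol of F6 and the phenol closes the ring to the thermodynamically preferred 2,4-cis flavan 11.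

Step 4. What may go wrong: slow addition of the hindered aryllithium to the deactivated phenoxide aldehyde with competing protonation of the aryllithium, and ionisation of the very electron-rich benzhydrol during isolation. Fallback (reversed polarity, forming C4–C4a instead of C4–C8'), setting out from 4 and returning at 8:
- Aryllithium 7 is quenched with DMF to give (2R,3R)-3,5,7-tris(benzyloxy)-2-[4-(benzyloxy)phenyl]chroman-8-carbaldehyde F7.
- F7, 3-(benzyloxy)phenol and PhB(OH)2 are heated in toluene with catalytic propionic acid and azeotropic removal of water. Boron holds phenol and aldehyde together so that only the ortho position para to the benzyloxy group is hydroxyalkylated, giving 7-(benzyloxy)-2-phenyl-4-[(2R,3R)-3,5,7-tris(benzyloxy)-2-[4-(benzyloxy)phenyl]chroman-8-yl]-4H-1,3,2-benzodioxaborinine F8, a storable masked form of the benzhydrol.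
- Exchange with propane-1,3-diol at room temperature releases 8 immediately before step 5.

Step 6. What may go wrong: hydrogenolytic opening of the benzylic O1–C2 bond of either pyran ring, or stalling at the secondary 3'-O-benzyl ether. Fallback (heterolytic instead of reductive cleavage), from 11 directly to 12: BCl3 with pentamethylbenzene in CH2Cl2 at −78 °C, the arene trapping each benzyl cation. No hydrogen and no metal are involved and no new compound arises (F0).

**Further compounds**

F1 | step 5 | 4-(benzyloxy)-2-[(tert-butoxycarbonyl)oxy]benzaldehyde | O=Cc1ccc(OCc2ccccc2)cc1OC(=O)OC(C)(C)C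
F2 | step 5 | (1R,2S)-2-phenylcyclohexyl vinyl ether | C=CO[C@@H]1CCCC[C@H]1c1ccccc1
F3 | step 5 | [(2R,3R)-3,5,7-tris(benzyloxy)-2-[4-(benzyloxy)phenyl]chroman-8-yl]magnesium bromide | Br[Mg]c1c(OCc5ccccc5)cc(OCc5ccccc5)c2c1O[C@H](c1ccc(OCc5ccccc5)cc1)[C@H](OCc5ccccc5)C2
F4 | step 5 | (2R,3R)-3,5,7-tris(benzyloxy)-2-[4-(benzyloxy)phenyl]-8-{(2S,4S)-7-(benzyloxy)-2-[(1R,2S)-2-phenylcyclohexyloxy]chroman-4-yl}chroman | O([C@@H]1CCCC[C@H]1c1ccccc1)[C@@H]2C[C@H](c3c(OCc5ccccc5)cc(OCc5ccccc5)c4c3O[C@H](c3ccc(OCc5ccccc5)cc3)[C@H](OCc5ccccc5)C4)c3ccc(OCc5ccccc5)cc3O2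
F5 | step 5 | (4S)-7-(benzyloxy)-4-[(2R,3R)-3,5,7-tris(benzyloxy)-2-[4-(benzyloxy)phenyl]chroman-8-yl]chroman-2-ol (both anomers) | OC2C[C@H](c3c(OCc5ccccc5)cc(OCc5ccccc5)c4c3O[C@H](c3ccc(OCc5ccccc5)cc3)[C@H](OCc5ccccc5)C4)c3ccc(OCc5ccccc5)cc3O2
F6 | step 5 | (3S)-3-[4-(benzyloxy)-2-hydroxyphenyl]-1-[4-(benzyloxy)phenyl]-3-[(2R,3R)-3,5,7-tris(benzyloxy)-2-[4-(benzyloxy)phenyl]chroman-8-yl]propan-1-ol (both carbinol epimers) | c5ccccc5COc1ccc(C(O)C[C@H](c3c(OCc5ccccc5)cc(OCc5ccccc5)c4c3O[C@H](c3ccc(OCc5ccccc5)cc3)[C@H](OCc5ccccc5)C4)c3ccc(OCc5ccccc5)cc3O)cc1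
F7 | step 4 | (2R,3R)-3,5,7-tris(benzyloxy)-2-[4-(benzyloxy)phenyl]chroman-8-carbaldehyde | O=Cc1c(OCc5ccccc5)cc(OCc5ccccc5)c2c1O[C@H](c1ccc(OCc5ccccc5)cc1)[C@H](OCc5ccccc5)C2
F8 | step 4 | 7-(benzyloxy)-2-phenyl-4-[(2R,3R)-3,5,7-tris(benzyloxy)-2-[4-(benzyloxy)phenyl]chroman-8-yl]-4H-1,3,2-benzodioxaborinine (both C4 epimers) | c1ccccc1B1OC(c3c(OCc5ccccc5)cc(OCc5ccccc5)c4c3O[C@H](c3ccc(OCc5ccccc5)cc3)[C@H](OCc5ccccc5)C4)c2ccc(OCc5ccccc5)cc2O1
F0 | step 6 | none | none
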